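Compare the charges first: the second end groups, at 0.0900 M, stand below the first end groups at 0.10 M, so they are the limiting reagent if one of each makes a link. Define the ceiling C as the second charge over the first, 90.0%: the part of the first end groups that can react.

| flask | first end groups | second end groups | scavenger | remark | time |
|---|---|---|---|---|---|
| dawn | 0.10 M | 0.090 M | 0.11 M | run made earlier |  |
| midnight | 0.10 M | 0.090 M | 0.22 M | run made earlier |  |
| south | 0.10 M | 0.0900 M | 0.120 M |  | 6.0 d |
| north-east | 0.10 M | 0.0900 M | 0.180 M |  | 6.0 d |
| south-east | 0.10 M | 0.0900 M | 0.0800 M |  | 6.0 d |

| run | time / d | first end groups / % | links / % |
|---|---|---|---|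
| dawn | 1.67 | 20 | 81 |
| dawn | 3.00 | 14 | 85 |
| dawn | 5.00 | 10 | 89 |
| dawn | 6.00 | 12 | 88 |
| midnight | 0.500 | 40 | 62 |
| midnight | 1.04 | 25 | 73 |
| midnight | 2.50 | 19 | 88 |
| midnight | 6.00 | 12 | 91 |

(scatter of a reading: 1.5 percentage points)

- a reading or a percentage of links counts all its forms, free or not

* part of the first end groups that has reacted at the end, south
* part of the first end groups that has reacted at the end, north-east
* part of the first end groups that has reacted at the end, south-east
* what raising the concentration of scavenger from its lowest to its highest value here does to the part of the first end groups that has reacted (changes below 5 percentage points count as none) (it rises / no change / it falls)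

Now build the ladder of times from the runs, with k the second-order rate constant. The midnight reading at 0.500 d gives k of about 36.5 M⁻¹ d⁻¹, a value that carries the reading's scatter. The fast rung is the inverse of k times the second charge, 0.305 d. The slow rung comes late, when the first end groups stand near their excess over the second end groups, and the second end groups then decay pseudo-first-order with half-life ln(2) over k times that excess, 1.90 d, longer than the fast rung. The asked 6.0 d is longer still, so expect a flask just under C, and the integrated rate law gives 88.9%.

Dawn and midnight both read 12% of first end groups at 6.00 d, with scavenger doubled. Yet both held more scavenger than second end groups, while south-east holds less. Take the same figure for south-east too, as an untested extension.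

The forecast agrees on south and north-east, at 89% and 89%, but parts from this reckoning on south-east with 79%, reasoning “If each link uses one scavenger, reaction stops near 80%”; its trend is "it rises".

The flasks give 89.0%, 89.0% and 89.0%, and the trend is "no change", a change of 0.071 percentage points.

    first end groups + second end groups → links + released group (k = 4.52 × 10⁻⁴ M⁻¹ s⁻¹)
    second end groups + released group ⇌ idle adduct, settled at all times (K = 4.20 M⁻¹)
    scavenger + released group → scavenged by-product (k = 0.00258 M⁻¹ s⁻¹)
    crystals ⇌ links, rate k4*(cs4 - [links]) while solid is left; crystals form when [links] > cs4 (solubility = 32.0 mM, k = 0.00460 s⁻¹)

In south-east the link-forming step had a half-life of 0.41 d at 0.249 d, short against the 6.0 d, and at the end, with scavenger down to 0.00510% of its charge, the released group stands free at 0.00894 M beside 0.0800 M of scavenged by-product, while 89.0% has reacted, just under C at 90.0%. In a further flask, like south-east but with 0.022 M of second end groups, C becomes 22.0%; that flask gives 22.0% reacted.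

The earlier runs and the new flask are calculated with constants of no real substance; scatter was added.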